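Ring B (C1–C5 with spiro C6; ring A = C7–C11) is disconnected across C1–C6 and C3–C4 into a three-carbon acrylate (C1–C3) and the acetyl unit (C5, C4) of a dimedone-derived β-diketone. The key step exploits that spiro C6 lies between two carbons of carbonyl origin (C5 in ring B, C7 in ring A): as a doubly activated carbon acid it undergoes an enantioselective Michael addition, and the acetyl enolate then closes ring B by Claisen acylation in the same flask, a [3+3] annulation that sets the C6 stereocentre. Both rings are then adjusted: Stork–Danheiser transpositions, directed epoxidation/hydride opening, bromomethylenation and Appel inversion.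

Key step: step 2

Remark: 3-ethoxy-5,5-dimethylcyclohex-2-en-1-one and 1,1,1,3,3,3-hexafluoropropan-2-yl acrylate are taken as purchasable; all spiro compounds carry the target's numbering (ring B C1–C5, spiro C6, ring A C7–C11 with C7 the carbinol carbon, C9 the bromide carbon, C11 the gem-dimethyl carbon).

Step 1
Reactants: 1 3-ethoxy-5,5-dimethylcyclohex-2-en-1-one
Product: 2 6-acetyl-3-ethoxy-5,5-dimethylcyclohex-2-en-1-one (racemic, largely enolised)
Conditions: LiN(SiMe3)2 (2.2 equiv), THF, −78 °C; 1-acetylimidazole (1.1 equiv), −78 → 0 °C; 1 M HCl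
Reagents that add atoms: 1-acetylimidazole CC(=O)n1ccnc1
Why: Kinetic α′-deprotonation of the vinylogous ester occurs at C6, its only sp3 α-carbon, and the lithium enolate should be C-acylated by the acyl azole (crossed Claisen acylation), the second equivalent of base storing the product as its diketonate.

Step 2
Reactants: 2 6-acetyl-3-ethoxy-5,5-dimethylcyclohex-2-en-1-one; 3 1,1,1,3,3,3-hexafluoropropan-2-yl acrylate
Product: 5 (6R)-9-ethoxy-11,11-dimethylspiro[5.5]undec-8-ene-3,5,7-trione, via Michael adduct 4 (not isolated)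
Conditions: thiourea from 9-amino-9-deoxy-epi-quinine or -epi-quinidine and 3,5-bis(trifluoromethyl)phenyl isothiocyanate (10 mol %, whichever series gives (R)-4), 3 (1.1 equiv), toluene, −20 °C → rt; then LiN(SiMe3)2 (2.5 equiv), THF, −78 → 0 °C; 1 M HCl
Reagents that add atoms: none
Why: The quinuclidine nitrogen of the bifunctional catalyst deprotonates the enolised β-diketone 2 while the thiourea hydrogen-bonds the acrylate carbonyl, so that C6 adds to the acrylate β-carbon (C1) and gives adduct 4 (bond C1–C6); LiN(SiMe3)2 then forms the enolate of the acetyl methyl group (C4), which attacks the activated ester carbonyl (C3), expels hexafluoroisopropoxide and is made irreversible by deprotonation of the new 1,3-dione (bond C3–C4). The closest known reactions are the Michael–Claisen [3+3] annulation of methyl ketones with acrylates to 4,4-disubstituted cyclohexane-1,3-diones and cinchona-thiourea-catalysed Michael additions of 1,3-dicarbonyl compounds to activated acrylates. Ring B is closed in the Claisen stage by a 6-exo-trig attack of the C4 enolate on the ester carbonyl (Dieckmann mode); no ring closes in the Michael stage. The only new stereocentre, C6, is set in the Michael stage by the catalyst, which should discriminate the enolate faces because C6 is flanked by the very different C11 gem-dimethyl carbon and C7 carbonyl; being quaternary it cannot epimerise later. The step needs C- over O-alkylation (soft conjugate addition, O-adducts revert), Claisen closure from C4 and not from the ring A γ-carbon C10 (the methyl ketone is the more acidic and less hindered site and only it leads to a stabilised dione enolate) and no retro-Claisen loss of the acetyl group (non-nucleophilic base, poorly nucleophilic fluoroalkoxide).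

Step 3
Reactants: 5 (6R)-9-ethoxy-11,11-dimethylspiro[5.5]undec-8-ene-3,5,7-trione
Product: 7 (6S)-7,11,11-trimethylspiro[5.5]undec-7-ene-3,5,9-trione, via tertiary carbinol 6 (not isolated)
Conditions: CeCl3 (4 equiv), MeLi (4 equiv), THF, −78 → 0 °C; then 1 M HCl, rt
Reagents that add atoms: methyllithium [Li]C; water O
Why: The ring B 1,3-dione is masked in the flask as its enolate, so the organocerium reagent should add only to the C7 carbonyl of the ring A vinylogous ester, and acid then expels the C7 hydroxyl and hydrolyses the enol ether (Stork–Danheiser 1,3-carbonyl transposition) to the C7-methyl enone without touching C6.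

Step 4
Reactants: 7 (6S)-7,11,11-trimethylspiro[5.5]undec-7-ene-3,5,9-trione
Product: 8 (6S)-3-(2-methylpropoxy)-7,11,11-trimethylspiro[5.5]undeca-3,7-diene-5,9-dione
Conditions: 2-methylpropan-1-ol (5 equiv), TsOH·H2O (5 mol %), benzene, reflux, azeotropic removal of water
Reagents that add atoms: 2-methylpropan-1-ol CC(C)CO
Why: Reversible acid-catalysed enol etherification of the 1,3-dione should place the alkoxy group on the unhindered C3 and leave the carbonyl at C5 beside quaternary C6 (thermodynamic control), the regiochemistry required for the later ring B transposition.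

Step 5
Reactants: 8 (6S)-3-(2-methylpropoxy)-7,11,11-trimethylspiro[5.5]undeca-3,7-diene-5,9-dione
Product: 9 (6S,9S)-9-hydroxy-3-(2-methylpropoxy)-7,11,11-trimethylspiro[5.5]undeca-3,7-dien-5-one
Conditions: RuCl[(S,S)-TsDPEN](p-cymene) (2 mol %), HCO2H/Et3N (5:2), CH2Cl2, rt
Reagents that add atoms: none
Why: Asymmetric transfer hydrogenation should reduce only the ring A enone carbonyl (the vinylogous ester carbonyl C5 is far less electrophilic), and the (S,S) catalyst, with the C7=C8 alkene taking the place of the arene of aryl ketones, is expected to set (9S) under catalyst control, placing the hydroxyl on the face of the C1H2 arm.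

Step 6
Reactants: 9 (6S,9S)-9-hydroxy-3-(2-methylpropoxy)-7,11,11-trimethylspiro[5.5]undeca-3,7-dien-5-one
Product: 10 (6S,7R,8S,9S)-7,8-epoxy-9-hydroxy-3-(2-methylpropoxy)-7,11,11-trimethylspiro[5.5]undec-3-en-5-one
Conditions: VO(acac)2 (5 mol %), t-BuOOH (1.5 equiv), CH2Cl2, 0 °C → rt
Reagents that add atoms: tert-butyl hydroperoxide CC(C)(C)OO
Why: Hydroxyl-directed epoxidation of the allylic alcohol delivers oxygen to the C7=C8 face syn to the C9 hydroxyl, which sets C7 relative to C9, while the electron-poor alkene of the ring B vinylogous ester should not react.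

Step 7
Reactants: 10 (6S,7R,8S,9S)-7,8-epoxy-9-hydroxy-3-(2-methylpropoxy)-7,11,11-trimethylspiro[5.5]undec-3-en-5-one
Product: 12 (6S,7S,9S)-7,9-dihydroxy-7,11,11-trimethylspiro[5.5]undec-4-en-3-one, via triol 11 (not isolated)
Conditions: LiAlH4 (4 equiv), THF, 0 → 50 °C; then 1 M HCl, THF, 0 °C → rt
Reagents that add atoms: water O
Why: Hydride should open the epoxide at the secondary carbon C8 from the face opposite the oxirane oxygen (SN2, trans-diaxial; C7 is tertiary and neopentyl), leaving the C7 alcohol cis to the C9 hydroxyl, and also reduce the C5 carbonyl, after which acid effects the Stork–Danheiser transposition in ring B to the C4=C5 enone with the carbonyl at C3.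

Step 8
Reactants: 12 (6S,7S,9S)-7,9-dihydroxy-7,11,11-trimethylspiro[5.5]undec-4-en-3-one
Product: 13 (3E,6S,7S,9S)-3-(bromomethylidene)-7,11,11-trimethylspiro[5.5]undec-4-ene-7,9-diol
Conditions: Ph3P(CH2Br)Br (3 equiv), NaN(SiMe3)2 (2.9 equiv), THF, −78 °C; then 12, −78 → 0 °C
Reagents that add atoms: (bromomethyl)triphenylphosphonium bromide BrC[P+](c1ccccc1)(c1ccccc1)c1ccccc1.[Br-]
Why: Wittig bromomethylenation should take place at the C3 carbonyl (1,2-addition, the β-carbon C5 being shielded by C6) in the presence of the free hydroxyls; both geometrical isomers are expected, with a modest preference for E because bromine is placed syn to the bulkier sp3 C2H2 side in the oxaphosphetane, and the E isomer is separated.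

Step 9
Reactants: 13 (3E,6S,7S,9S)-3-(bromomethylidene)-7,11,11-trimethylspiro[5.5]undec-4-ene-7,9-diol
Product: 14 (3E,6S,7S,9R)-9-bromo-3-(bromomethylidene)-7,11,11-trimethylspiro[5.5]undec-4-en-7-ol
Conditions: CBr4 (2 equiv), PPh3 (2.2 equiv), CH2Cl2, 0 °C → rt
Reagents that add atoms: carbon tetrabromide BrC(Br)(Br)Br
Why: In the Appel reaction the secondary C9 hydroxyl is activated as an alkoxyphosphonium ion and displaced by bromide with inversion (SN2, the axial leaving group being attacked from the open equatorial side), which should give the (9R) bromide trans to the C7 hydroxyl, while the tertiary C7 alcohol cannot be substituted.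

Compound list
1 | 3-ethoxy-5,5-dimethylcyclohex-2-en-1-one | CCOC1=CC(=O)CC(C)(C)C1 | starting material
2 | 6-acetyl-3-ethoxy-5,5-dimethylcyclohex-2-en-1-one (racemic, enolised) | CCOC1=CC(=O)C(C(C)=O)C(C)(C)C1 | intermediate
3 | 1,1,1,3,3,3-hexafluoropropan-2-yl acrylate | C=CC(=O)OC(C(F)(F)F)C(F)(F)F | starting material
4 | Michael adduct (not isolated): 1,1,1,3,3,3-hexafluoropropan-2-yl 3-[(1R)-1-acetyl-4-ethoxy-6,6-dimethyl-2-oxocyclohex-3-en-1-yl]propanoate | CCOC1=CC(=O)[C@@](CCC(=O)OC(C(F)(F)F)C(F)(F)F)(C(C)=O)C(C)(C)C1 | intermediate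
5 | (6R)-9-ethoxy-11,11-dimethylspiro[5.5]undec-8-ene-3,5,7-trione | O=C1CC(=O)CC[C@]12C(=O)C=C(OCC)CC2(C)C | intermediate
6 | tertiary carbinol (not isolated): (6S)-9-ethoxy-7-hydroxy-7,11,11-trimethylspiro[5.5]undec-8-ene-3,5-dione, C7 epimers | O=C1CC(=O)CC[C@]12C(C)(O)C=C(OCC)CC2(C)C | intermediate
7 | (6S)-7,11,11-trimethylspiro[5.5]undec-7-ene-3,5,9-trione | O=C1CC(=O)CC[C@]12C(C)=CC(=O)CC2(C)C | intermediate
8 | (6S)-3-(2-methylpropoxy)-7,11,11-trimethylspiro[5.5]undeca-3,7-diene-5,9-dione | CC(C)COC1=CC(=O)[C@]2(CC1)C(C)=CC(=O)CC2(C)C | intermediate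
9 | (6S,9S)-9-hydroxy-3-(2-methylpropoxy)-7,11,11-trimethylspiro[5.5]undeca-3,7-dien-5-one | CC(C)COC1=CC(=O)[C@]2(CC1)C(C)=C[C@@H](O)CC2(C)C | intermediate
10 | (6S,7R,8S,9S)-7,8-epoxy-9-hydroxy-3-(2-methylpropoxy)-7,11,11-trimethylspiro[5.5]undec-3-en-5-one | CC(C)COC1=CC(=O)[C@]2(CC1)[C@@]3(C)O[C@H]3[C@@H](O)CC2(C)C | intermediate
11 | triol (not isolated): (6R,7S,9S)-3-(2-methylpropoxy)-7,11,11-trimethylspiro[5.5]undec-3-ene-5,7,9-triol, C5 epimers | CC(C)COC1=CC(O)[C@]2(CC1)[C@@](C)(O)C[C@@H](O)CC2(C)C | intermediate
12 | (6S,7S,9S)-7,9-dihydroxy-7,11,11-trimethylspiro[5.5]undec-4-en-3-one | O=C1C=C[C@]2(CC1)[C@@](C)(O)C[C@@H](O)CC2(C)C | intermediate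
13 | (3E,6S,7S,9S)-3-(bromomethylidene)-7,11,11-trimethylspiro[5.5]undec-4-ene-7,9-diol | Br/C=C1/C=C[C@]2(CC1)[C@@](C)(O)C[C@@H](O)CC2(C)C | intermediate
14 | (3E,6S,7S,9R)-9-bromo-3-(bromomethylidene)-7,11,11-trimethylspiro[5.5]undec-4-en-7-ol | CC1(C)C[C@@H](Br)C[C@](C)(O)[C@@]12C=C/C(=C/Br)CC2 | target

Total step count: 9. Longest linear sequence: 9 steps (1 → 14).

Steps most likely to fail

Step 2. The conjugate addition may be slow and weakly face-selective because C6 is neopentyl and the donor is strongly enolised; an uncatalysed background reaction or acyl transfer from the activated ester to the enol oxygen could then compete, and in the basic stage cleavage of the acetyl group could compete with ring closure. The sense of induction also has to be established; both pseudoenantiomers of the catalyst are available. Fallback: from 2, a palladium-catalysed asymmetric allylic alkylation of the β-diketone (Tsuji–Trost type; Pd2(dba)3 as source of zerovalent palladium, a chiral trans-cyclohexane-1,2-diamine bis(2-diphenylphosphinobenzamide) ligand, allyl acetate) should give (6R)-6-acetyl-3-ethoxy-5,5-dimethyl-6-(prop-2-en-1-yl)cyclohex-2-en-1-one F1. Hydroboration with 9-BBN and oxidation with NaBO3 should give the primary alcohol (6R)-6-acetyl-3-ethoxy-6-(3-hydroxypropyl)-5,5-dimethylcyclohex-2-en-1-one F2, and oxidation (TEMPO, PhI(OAc)2, aqueous MeCN) the acid 3-[(1R)-1-acetyl-4-ethoxy-6,6-dimethyl-2-oxocyclohex-3-en-1-yl]propanoic acid F3. Me3SiCHN2 should give methyl 3-[(1R)-1-acetyl-4-ethoxy-6,6-dimethyl-2-oxocyclohex-3-en-1-yl]propanoate F4, and LiN(SiMe3)2 then closes ring B by Claisen condensation and returns to 5.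

Step 8. Oxaphosphetane formation may show little geometric control, since bromine syn to C4–H and bromine syn to C2H2 differ only slightly in strain, and the basic ylide may enolise the ketone. Fallback: from 12 the olefination is run without regard to geometry and the isomers are separated. The unwanted (3Z,6S,7S,9S)-3-(bromomethylidene)-7,11,11-trimethylspiro[5.5]undec-4-ene-7,9-diol F5 is re-equilibrated by triplet-sensitised photoisomerisation (thioxanthen-9-one, 405 nm, MeCN) and separated again, returning to 13.

Step 9. E2 elimination of the axial alkoxyphosphonium ion (antiperiplanar hydrogens at C8 and C10), capture of phosphorus by the cis C7 hydroxyl, or ionisation may compete with the SN2 displacement. Fallback: from 13, selective sulfonylation of the secondary hydroxyl (Tf2O, pyridine, CH2Cl2, −40 °C) should give (3E,6S,7S,9S)-3-(bromomethylidene)-7-hydroxy-7,11,11-trimethylspiro[5.5]undec-4-en-9-yl trifluoromethanesulfonate F6. This discrete sulfonate is displaced with inversion by Bu4NBr at −20 → 0 °C, returning to 14.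

Further compounds
F1 | step 2 | (6R)-6-acetyl-3-ethoxy-5,5-dimethyl-6-(prop-2-en-1-yl)cyclohex-2-en-1-one | C=CC[C@@]1(C(C)=O)C(=O)C=C(OCC)CC1(C)C
F2 | step 2 | (6R)-6-acetyl-3-ethoxy-6-(3-hydroxypropyl)-5,5-dimethylcyclohex-2-en-1-one | OCCC[C@@]1(C(C)=O)C(=O)C=C(OCC)CC1(C)C
F3 | step 2 | 3-[(1R)-1-acetyl-4-ethoxy-6,6-dimethyl-2-oxocyclohex-3-en-1-yl]propanoic acid | OC(=O)CC[C@@]1(C(C)=O)C(=O)C=C(OCC)CC1(C)C
F4 | step 2 | methyl 3-[(1R)-1-acetyl-4-ethoxy-6,6-dimethyl-2-oxocyclohex-3-en-1-yl]propanoate | COC(=O)CC[C@@]1(C(C)=O)C(=O)C=C(OCC)CC1(C)C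
F5 | step 8 | (3Z,6S,7S,9S)-3-(bromomethylidene)-7,11,11-trimethylspiro[5.5]undec-4-ene-7,9-diol | Br\C=C1/C=C[C@]2(CC1)[C@@](C)(O)C[C@@H](O)CC2(C)C
F6 | step 9 | (3E,6S,7S,9S)-3-(bromomethylidene)-7-hydroxy-7,11,11-trimethylspiro[5.5]undec-4-en-9-yl trifluoromethanesulfonate | Br/C=C1/C=C[C@]2(CC1)[C@@](C)(O)C[C@@H](OS(=O)(=O)C(F)(F)F)CC2(C)C
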